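Ring A of the target (C1–C5, C10; labdane numbering) is made by enlarging a cyclopentane. An A-nor trans-hydrindane carries, on carbinol carbon C3, a 2-methyloxirane that is the future C4 and C18. Lewis acid opens the epoxide at its tertiary carbon and the C3–C5 bond migrates to it (semipinacol). This one step creates the six-membered ring, the quaternary centre C4 with its methyl and hydroxymethyl groups in the correct sense (inversion at the epoxide carbon), the C3 carbonyl that becomes the acetate, and keeps the trans ring fusion. The precursor, complete in ring B and side chain, comes from an NHC benzoin desymmetrisation of a 2-methylcyclohexane-1,3-dione.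

Key step: step 13

Remark: carbons carry the labdane numbers of the target (C17 exocyclic CH2, C18 the CH2O on C4, C20 the angular methyl); "A-nor" means C3 is bonded directly to C5; for each chiral catalyst or ligand the enantiomer is assumed whose sense of induction gives the configuration drawn; the CIP label of C10 changes from R to S once the C9 oxygen is gone, with no change in geometry.

Step 1
Reactants: 1 2-methylcyclohexane-1,3-dione; 2 acrolein
Product: 3 3-(1-methyl-2,6-dioxocyclohexyl)propanal
Conditions: H2O, 23 °C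
Reagents that add atoms: none
Why: Michael addition of the acidic 1,3-dione to the enal attaches C1–C3 to the future C10 and leaves two enantiotopic ring ketones (the future C5 and C9); no stereocentre is formed.

Step 2
Reactants: 3 3-(1-methyl-2,6-dioxocyclohexyl)propanal
Product: 4 (3aR,7aS)-7a-hydroxy-3a-methylhexahydro-1H-indene-1,4(2H)-dione
Conditions: aminoindanol-derived N-pentafluorophenyl triazolium tetrafluoroborate (10 mol%), Et3N (10 mol%), toluene, 23 °C
Reagents that add atoms: none
Why: NHC-catalysed intramolecular crossed benzoin reaction in which the Breslow intermediate of the aldehyde adds (5-exo) to one of the two enantiotopic ketones, so the chiral carbene sets C10 and the cis-fused tertiary alcohol at C5 in one desymmetrising ring closure.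

Step 3
Reactants: 4 (3aR,7aS)-7a-hydroxy-3a-methylhexahydro-1H-indene-1,4(2H)-dione
Product: 6 (R)-3a-methyl-1-(triethylsilyloxy)-2,3,3a,5,6,7-hexahydro-4H-inden-4-one, via samarium enolate 5 (not isolated)
Conditions: SmI2 (2.2 equiv), THF, −78 °C; then Et3SiCl, HMPA, −78 to 0 °C
Reagents that add atoms: chlorotriethylsilane CC[Si](Cl)(CC)CC
Why: SmI2 reductive cleavage of the alpha-hydroxy ketone C5–O bond should give the regiodefined C3=C5 samarium enolate, and its O-silylation masks the five-ring ketone so that the C9 ketone, enolisable only toward C8, is the single remaining carbonyl.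

Step 4
Reactants: 6 (R)-3a-methyl-1-(triethylsilyloxy)-2,3,3a,5,6,7-hexahydro-4H-inden-4-one
Product: 10 (R)-3a-methyl-5-methylidene-1-(triethylsilyloxy)-2,3,3a,5,6,7-hexahydro-4H-inden-4-one, via lithium enolate 7 (not isolated), via Mannich base 8 (not isolated), via ammonium iodide 9 (not isolated)
Conditions: LDA, THF, −78 °C; CH2=NMe2+ I−, −78 to 0 °C; then MeI, 23 °C; then DBU, CH2Cl2, 23 °C
Reagents that add atoms: N,N-dimethylmethyleneiminium iodide C=[N+](C)C.[I-]
Why: Mannich reaction of the only possible ketone enolate with Eschenmoser's salt, then N-methylation and E1cB loss of trimethylamine (alpha-methylenation), installs C17 as the exocyclic methylene on C8.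

Step 5
Reactants: 11 tert-butyl(but-3-yn-1-yloxy)dimethylsilane
Product: 14 (E)-5-(tert-butyldimethylsilyloxy)-3-methylpent-2-en-1-ol, via alkenylalane 12 (not isolated), via lithium alanate 13 (not isolated)
Conditions: Me3Al, Cp2ZrCl2 (20 mol%), CH2Cl2, 23 °C; then n-BuLi, THF, −78 °C; (CH2O)n, −78 to 23 °C
Reagents that add atoms: trimethylaluminium C[Al](C)C; paraformaldehyde (formaldehyde unit) C=O
Why: zirconium-catalysed syn-carboalumination of the terminal alkyne (Negishi reaction) places methyl and aluminium cis, and hydroxymethylation of the derived alanate occurs with retention, which fixes the E geometry of the future C13=C14 alkene.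

Step 6
Reactants: 14 (E)-5-(tert-butyldimethylsilyloxy)-3-methylpent-2-en-1-ol
Product: 15 (E)-5-(tert-butyldimethylsilyloxy)-1-(tert-butyldiphenylsilyloxy)-3-methylpent-2-ene
Conditions: TBDPSCl, imidazole, CH2Cl2, 23 °C
Reagents that add atoms: tert-butyl(chloro)diphenylsilane CC(C)(C)[Si](Cl)(c1ccccc1)c1ccccc1
Why: silylation of the primary allylic alcohol with the bulky chlorosilane installs the C15 protecting group that is carried to the last step.

Step 7
Reactants: 15 (E)-5-(tert-butyldimethylsilyloxy)-1-(tert-butyldiphenylsilyloxy)-3-methylpent-2-ene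
Product: 16 (E)-5-(tert-butyldiphenylsilyloxy)-3-methylpent-3-en-1-ol
Conditions: PPTS, EtOH, 40 °C
Reagents that add atoms: none
Why: mild acid-catalysed solvolysis should cleave the less hindered tert-butyldimethylsilyl ether while the tert-butyldiphenylsilyl ether is stable.

Step 8
Reactants: 16 (E)-5-(tert-butyldiphenylsilyloxy)-3-methylpent-3-en-1-ol
Product: 17 (E)-tert-butyl[(5-iodo-3-methylpent-2-en-1-yl)oxy]diphenylsilane
Conditions: I2, PPh3, imidazole, CH2Cl2, 0 °C
Reagents that add atoms: iodine II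
Why: Appel-type iodination converts the primary alcohol into the iodide needed for iodine–lithium exchange.

Step 9
Reactants: 17 (E)-tert-butyl[(5-iodo-3-methylpent-2-en-1-yl)oxy]diphenylsilane; 10 (R)-3a-methyl-5-methylidene-1-(triethylsilyloxy)-2,3,3a,5,6,7-hexahydro-4H-inden-4-one
Product: 20 (9R,10R)-15-(tert-butyldiphenylsilyloxy)-3-(triethylsilyloxy)-A-nor-ent-labda-3(5),8(17),13E-trien-9-yl methyl carbonate, via organolithium 18 (not isolated), via lithium alkoxide 19 (not isolated)
Conditions: t-BuLi (2.1 equiv), Et2O–pentane, −78 °C; then 10, −78 °C; then ClCO2Me, −78 to 0 °C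
Reagents that add atoms: methyl chloroformate COC(Cl)=O
Why: iodine–lithium exchange gives the primary alkyllithium, which should add 1,2 to the non-enolisable enone carbonyl from the face opposite the axial C20 methyl, and the tertiary alkoxide is trapped in situ as the methyl carbonate (the C9 configuration is reset in step 10).

Step 10
Reactants: 20 (9R,10R)-15-(tert-butyldiphenylsilyloxy)-3-(triethylsilyloxy)-A-nor-ent-labda-3(5),8(17),13E-trien-9-yl methyl carbonate
Product: 21 (9R,10S)-15-(tert-butyldiphenylsilyloxy)-3-(triethylsilyloxy)-A-nor-ent-labda-3(5),8(17),13E-triene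
Conditions: Pd(OAc)2 (5 mol%), n-Bu3P (20 mol%), HCO2NH4, Et3N, THF, 65 °C
Reagents that add atoms: none
Why: palladium-catalysed formate hydrogenolysis of the tertiary allylic carbonate (Tsuji–Trost type), in which the pi-allyl complex carries palladium on the face away from the axial C20 methyl and transfers hydride to the more substituted terminus C9, so that C8=C17 stays exocyclic and the C9 side chain becomes equatorial (9R).

Step 11
Reactants: 21 (9R,10S)-15-(tert-butyldiphenylsilyloxy)-3-(triethylsilyloxy)-A-nor-ent-labda-3(5),8(17),13E-triene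
Product: 24 (3R,5S,9R,10S)-15-(tert-butyldiphenylsilyloxy)-3-(prop-1-en-2-yl)-A-nor-ent-labda-8(17),13E-dien-3-ol, via lithium enolate 22 (not isolated), via trans-ketone 23 (not isolated)
Conditions: MeLi, THF, 0 to 23 °C; then 2,6-di-tert-butyl-4-methylphenol, −78 °C; then CH2=C(CH3)MgBr–CeCl3, THF, −78 °C
Reagents that add atoms: isopropenylmagnesium bromide C=C(C)[Mg]Br
Why: methyllithium cleaves the silyl enol ether to the C3=C5 lithium enolate, the hindered phenol should protonate C5 kinetically on the face opposite the axial C20 methyl (trans ring fusion, 5S), and the epimerisable ketone is consumed at once by 1,2-addition of the weakly basic organocerium reagent anti to the same methyl group (3R).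

Step 12
Reactants: 24 (3R,5S,9R,10S)-15-(tert-butyldiphenylsilyloxy)-3-(prop-1-en-2-yl)-A-nor-ent-labda-8(17),13E-dien-3-ol
Product: 25 (3R,5S,9R,10S)-15-(tert-butyldiphenylsilyloxy)-3-[(R)-2-methyloxiran-2-yl]-A-nor-ent-labda-8(17),13E-dien-3-ol
Conditions: Hf(OtBu)4 (10 mol%), chiral bishydroxamic acid ligand (11 mol%), cumene hydroperoxide, toluene, 0 °C
Reagents that add atoms: cumene hydroperoxide CC(C)(OO)c1ccccc1
Why: hydroxyl-directed, ligand-controlled epoxidation of the tertiary allylic alcohol (hafnium–bishydroxamic acid catalysis), in which only the isopropenyl alkene is bound through the metal alkoxide, so C8=C17 and C13=C14 are not touched, and the ligand enantiomer rather than the small intrinsic bias of the two ring carbons on C3 should deliver oxygen to the face that makes C4 of the epoxide R.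

Step 13
Reactants: 25 (3R,5S,9R,10S)-15-(tert-butyldiphenylsilyloxy)-3-[(R)-2-methyloxiran-2-yl]-A-nor-ent-labda-8(17),13E-dien-3-ol
Product: 26 (4S,5S,9R,10S)-15-(tert-butyldiphenylsilyloxy)-18-hydroxy-ent-labda-8(17),13E-dien-3-one
Conditions: ZnBr2 (1.0 equiv), CH2Cl2, 0 to 23 °C
Reagents that add atoms: none
Why: ZnBr2 coordinates the epoxide oxygen and ionises the C4–O bond at the tertiary epoxide carbon while the C3–C5 ring bond, antiperiplanar to it, shifts from the carbinol carbon C3 to C4 and the C3 hydroxyl collapses to the ketone. The closest known reaction type is the semipinacol rearrangement of alpha-hydroxy epoxides to beta-hydroxy ketones, with ring enlargement of 1-(oxiranyl)cycloalkanols. Ring A (C1–C5, C10) is closed by this 1,2-alkyl shift, that is by insertion of C4 into the C3–C5 bond of the cyclopentane, not by an exo or endo cyclisation. The new quaternary centre C4 is set by inversion at the epoxide carbon, so the (R)-epoxide should give the (S)-centre with axial methyl and equatorial CH2OH, and C5 migrates with retention, so the trans ring fusion from step 11 is kept. The step needs C5 rather than C2 to migrate and the two other alkenes to stay untouched: the more substituted methine C5 is the better migrating group, and a mild zinc halide at or below room temperature should not ionise or isomerise the exocyclic methylene or the allylic silyl ether.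

Step 14
Reactants: 26 (4S,5S,9R,10S)-15-(tert-butyldiphenylsilyloxy)-18-hydroxy-ent-labda-8(17),13E-dien-3-one
Product: 27 (4S,5S,9R,10S)-15-(tert-butyldiphenylsilyloxy)-3-oxo-ent-labda-8(17),13E-dien-18-yl (E)-2-methylbut-2-enoate
Conditions: (E)-2-methylbut-2-enoyl chloride, pyridine, DMAP (cat.), CH2Cl2, 0 °C
Reagents that add atoms: tigloyl chloride C/C=C(\C)C(Cl)=O
Why: acylation of the primary neopentyl alcohol under mild amine base, which should avoid retro-aldol loss of formaldehyde from the beta-hydroxy ketone.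

Step 15
Reactants: 27 (4S,5S,9R,10S)-15-(tert-butyldiphenylsilyloxy)-3-oxo-ent-labda-8(17),13E-dien-18-yl (E)-2-methylbut-2-enoate
Product: 28 (3R,4S,5S,9R,10S)-15-(tert-butyldiphenylsilyloxy)-3-hydroxy-ent-labda-8(17),13E-dien-18-yl (E)-2-methylbut-2-enoate
Conditions: NaBH4, MeOH–THF, −20 °C
Reagents that add atoms: none
Why: axial hydride attack on the C3 ketone, on the face opposite the axial C4 methyl, should give the equatorial (3R)-alcohol, while the conjugated ester is inert to NaBH4 at this temperature.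

Step 16
Reactants: 28 (3R,4S,5S,9R,10S)-15-(tert-butyldiphenylsilyloxy)-3-hydroxy-ent-labda-8(17),13E-dien-18-yl (E)-2-methylbut-2-enoate
Product: 29 (3R,4S,5S,9R,10S)-3-acetoxy-15-(tert-butyldiphenylsilyloxy)-ent-labda-8(17),13E-dien-18-yl (E)-2-methylbut-2-enoate
Conditions: Ac2O, pyridine, DMAP (cat.), CH2Cl2, 23 °C
Reagents that add atoms: acetic anhydride CC(=O)OC(C)=O
Why: nucleophile-catalysed acetylation of the hindered secondary alcohol.

Step 17
Reactants: 29 (3R,4S,5S,9R,10S)-3-acetoxy-15-(tert-butyldiphenylsilyloxy)-ent-labda-8(17),13E-dien-18-yl (E)-2-methylbut-2-enoate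
Product: 30 (3R,4S,5S,9R,10S)-3-acetoxy-15-hydroxy-ent-labda-8(17),13E-dien-18-yl (E)-2-methylbut-2-enoate
Conditions: HF·pyridine, pyridine, THF, 0 to 23 °C
Reagents that add atoms: none
Why: buffered fluoride cleavage of the silyl ether should free the allylic C15 alcohol without touching the two esters or the alkenes.

Compound list
1 | 2-methylcyclohexane-1,3-dione | CC1C(=O)CCCC1=O | starting material
2 | acrolein (prop-2-enal) | C=CC=O | starting material
3 | 3-(1-methyl-2,6-dioxocyclohexyl)propanal | CC1(CCC=O)C(=O)CCCC1=O | intermediate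
4 | (3aR,7aS)-7a-hydroxy-3a-methylhexahydro-1H-indene-1,4(2H)-dione (cis-fused ketol, OH cis to CH3) | O=C1CCC[C@@]2(O)C(=O)CC[C@@]12C | intermediate
5 | samarium enolate: diiodosamarium (R)-3a-methyl-4-oxo-3,3a,4,5,6,7-hexahydro-2H-inden-1-olate | O=C1CCCC2=C(O[Sm](I)I)CC[C@@]12C | intermediate
6 | (R)-3a-methyl-1-(triethylsilyloxy)-2,3,3a,5,6,7-hexahydro-4H-inden-4-one | O=C1CCCC2=C(O[Si](CC)(CC)CC)CC[C@@]12C | intermediate
7 | lithium enolate of 6 (C4–OLi, C4=C5 in indene numbering) | [Li]OC1=CCCC2=C(O[Si](CC)(CC)CC)CC[C@@]12C | intermediate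
8 | Mannich base: (3aR)-5-[(dimethylamino)methyl]-3a-methyl-1-(triethylsilyloxy)-2,3,3a,5,6,7-hexahydro-4H-inden-4-one (C5 epimers) | CN(C)CC1CCC2=C(O[Si](CC)(CC)CC)CC[C@@]2(C)C1=O | intermediate
9 | trimethylammonium iodide of 8 | C[N+](C)(C)CC1CCC2=C(O[Si](CC)(CC)CC)CC[C@@]2(C)C1=O.[I-] | intermediate
10 | (R)-3a-methyl-5-methylidene-1-(triethylsilyloxy)-2,3,3a,5,6,7-hexahydro-4H-inden-4-one | C=C1CCC2=C(O[Si](CC)(CC)CC)CC[C@@]2(C)C1=O | intermediate
11 | tert-butyl(but-3-yn-1-yloxy)dimethylsilane | C#CCCO[Si](C)(C)C(C)(C)C | starting material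
12 | alkenylalane: [(E)-4-(tert-butyldimethylsilyloxy)-2-methylbut-1-en-1-yl]dimethylalane | C[Al](C)/C=C(\C)CCO[Si](C)(C)C(C)(C)C | intermediate
13 | lithium butyl(dimethyl)alanate of 12 | [Li+].CCCC[Al-](C)(C)/C=C(\C)CCO[Si](C)(C)C(C)(C)C | intermediate
14 | (E)-5-(tert-butyldimethylsilyloxy)-3-methylpent-2-en-1-ol | OC/C=C(\C)CCO[Si](C)(C)C(C)(C)C | intermediate
15 | (E)-5-(tert-butyldimethylsilyloxy)-1-(tert-butyldiphenylsilyloxy)-3-methylpent-2-ene | CC(C)(C)[Si](C)(C)OCC/C(C)=C/CO[Si](c1ccccc1)(c1ccccc1)C(C)(C)C | intermediate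
16 | (E)-5-(tert-butyldiphenylsilyloxy)-3-methylpent-3-en-1-ol | OCC/C(C)=C/CO[Si](c1ccccc1)(c1ccccc1)C(C)(C)C | intermediate
17 | (E)-tert-butyl[(5-iodo-3-methylpent-2-en-1-yl)oxy]diphenylsilane | ICC/C(C)=C/CO[Si](c1ccccc1)(c1ccccc1)C(C)(C)C | intermediate
18 | organolithium: (E)-[5-(tert-butyldiphenylsilyloxy)-3-methylpent-3-en-1-yl]lithium | [Li]CC/C(C)=C/CO[Si](c1ccccc1)(c1ccccc1)C(C)(C)C | intermediate
19 | lithium alkoxide of the 1,2-adduct of 18 to 10 (C9–OLi, chain trans to C20) | C=C1CCC2=C(O[Si](CC)(CC)CC)CC[C@@]2(C)[C@@]1(O[Li])CC/C(C)=C/CO[Si](c3ccccc3)(c3ccccc3)C(C)(C)C | intermediate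
20 | (9R,10R)-15-(tert-butyldiphenylsilyloxy)-3-(triethylsilyloxy)-A-nor-ent-labda-3(5),8(17),13E-trien-9-yl methyl carbonate | C=C1CCC2=C(O[Si](CC)(CC)CC)CC[C@@]2(C)[C@@]1(OC(=O)OC)CC/C(C)=C/CO[Si](c3ccccc3)(c3ccccc3)C(C)(C)C | intermediate
21 | (9R,10S)-15-(tert-butyldiphenylsilyloxy)-3-(triethylsilyloxy)-A-nor-ent-labda-3(5),8(17),13E-triene | C=C1CCC2=C(O[Si](CC)(CC)CC)CC[C@@]2(C)[C@@H]1CC/C(C)=C/CO[Si](c3ccccc3)(c3ccccc3)C(C)(C)C | intermediate
22 | lithium enolate of 23 (C3–OLi, C3=C5) | C=C1CCC2=C(O[Li])CC[C@@]2(C)[C@@H]1CC/C(C)=C/CO[Si](c3ccccc3)(c3ccccc3)C(C)(C)C | intermediate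
23 | (5S,9R,10S)-15-(tert-butyldiphenylsilyloxy)-A-nor-ent-labda-8(17),13E-dien-3-one (trans-fused) | C=C1CC[C@H]2[C@@](C)(CCC2=O)[C@@H]1CC/C(C)=C/CO[Si](c3ccccc3)(c3ccccc3)C(C)(C)C | intermediate
24 | (3R,5S,9R,10S)-15-(tert-butyldiphenylsilyloxy)-3-(prop-1-en-2-yl)-A-nor-ent-labda-8(17),13E-dien-3-ol (OH cis to C20) | C=C1CC[C@H]2[C@@](C)(CC[C@]2(O)C(C)=C)[C@@H]1CC/C(C)=C/CO[Si](c3ccccc3)(c3ccccc3)C(C)(C)C | intermediate
25 | (3R,5S,9R,10S)-15-(tert-butyldiphenylsilyloxy)-3-[(R)-2-methyloxiran-2-yl]-A-nor-ent-labda-8(17),13E-dien-3-ol | C=C1CC[C@H]2[C@@](C)(CC[C@]2(O)[C@@]3(C)CO3)[C@@H]1CC/C(C)=C/CO[Si](c4ccccc4)(c4ccccc4)C(C)(C)C | intermediate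
26 | (4S,5S,9R,10S)-15-(tert-butyldiphenylsilyloxy)-18-hydroxy-ent-labda-8(17),13E-dien-3-one | C=C1CC[C@H]2[C@@](C)(CCC(=O)[C@]2(C)CO)[C@@H]1CC/C(C)=C/CO[Si](c3ccccc3)(c3ccccc3)C(C)(C)C | intermediate
27 | (4S,5S,9R,10S)-15-(tert-butyldiphenylsilyloxy)-3-oxo-ent-labda-8(17),13E-dien-18-yl (E)-2-methylbut-2-enoate | C=C1CC[C@H]2[C@@](C)(CCC(=O)[C@]2(C)COC(=O)/C(C)=C/C)[C@@H]1CC/C(C)=C/CO[Si](c3ccccc3)(c3ccccc3)C(C)(C)C | intermediate
28 | (3R,4S,5S,9R,10S)-15-(tert-butyldiphenylsilyloxy)-3-hydroxy-ent-labda-8(17),13E-dien-18-yl (E)-2-methylbut-2-enoate | C=C1CC[C@H]2[C@@](C)(CC[C@@H](O)[C@]2(C)COC(=O)/C(C)=C/C)[C@@H]1CC/C(C)=C/CO[Si](c3ccccc3)(c3ccccc3)C(C)(C)C | intermediate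
29 | (3R,4S,5S,9R,10S)-3-acetoxy-15-(tert-butyldiphenylsilyloxy)-ent-labda-8(17),13E-dien-18-yl (E)-2-methylbut-2-enoate | C=C1CC[C@H]2[C@@](C)(CC[C@@H](OC(C)=O)[C@]2(C)COC(=O)/C(C)=C/C)[C@@H]1CC/C(C)=C/CO[Si](c3ccccc3)(c3ccccc3)C(C)(C)C | intermediate
30 | (3R,4S,5S,9R,10S)-3-acetoxy-15-hydroxy-ent-labda-8(17),13E-dien-18-yl (E)-2-methylbut-2-enoate | C=C1CC[C@H]2[C@@](C)(CC[C@@H](OC(C)=O)[C@]2(C)COC(=O)/C(C)=C/C)[C@@H]1CC/C(C)=C/CO | target

Total step count: 17. Longest linear sequence: 13 steps (steps 1–4 and 9–17); steps 5–8 make the side-chain iodide.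

Steps most likely to fail

Step 11. What may go wrong: protonation of the ring-fusion enolate on the face of the angular methyl, or epimerisation of the trans-ketone before the organocerium reagent adds, would lead into the cis-fused series. Fallback: setting out from 21, cyclopropanation of the silyl enol ether with Et2Zn and 1,1-diiodoethane (Furukawa-modified Simmons–Smith reaction) should give the siloxycyclopropane F1. FeCl3 in DMF should cleave its internal C3–C5 bond oxidatively to the ring-enlarged beta-chloro ketone F2, and NaOAc in MeOH should eliminate HCl to the 4-methyl enone F3. Li in liquid NH3 (just over two equivalents, to spare the allylic silyl ether) followed by gaseous formaldehyde (reductive alkylation) should protonate C5 axially, so that the trans fusion is set in the six-membered ring, and hydroxymethylate C4 on the face opposite the C20 methyl. This comes back to the route at 26 and makes steps 12 and 13 unnecessary; ring A is still formed from the cyclopentane.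

Step 12. What may go wrong: the facial preference of the catalyst may be opposed by the substrate, giving the C4 epimer of the epoxide, or turnover may be slow at the hindered 1,1-disubstituted alkene. Fallback: setting out from 23 (generated as in step 11), aldol addition of the lithium enolate of (2R,5R)-2-tert-butyl-5-methyl-1,3-dioxolan-4-one (made from (R)-lactic acid and pivalaldehyde; the ketone enters opposite the tert-butyl group) should give the dioxolanone adduct F4, with C4 fixed by the reagent. LiAlH4 should reduce the dioxolanone to the triol F5, and Mitsunobu cyclodehydration (PPh3, DIAD) of the primary–tertiary 1,2-diol should close the epoxide with retention at C4. This comes back to the route at 25.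

Step 13. What may go wrong: opening of the zinc-activated epoxide by bromide, or loss of a proton to an allylic alcohol, may compete with the 1,2-shift, and the exocyclic alkene may isomerise if acid is set free. Fallback: setting out from 25, silylation with N-(trimethylsilyl)imidazole should give the epoxy silyl ether F6. The bulky, halide-free Lewis acid methylaluminium bis(4-bromo-2,6-di-tert-butylphenoxide) in CH2Cl2 at −78 °C should then promote the rearrangement of the epoxy silyl ether (the same anti 1,2-shift of C5) to the beta-silyloxy ketone F7, and K2CO3 in MeOH should cleave the trimethylsilyl ether. This comes back to the route at 26.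

Further compounds
F1 | step 11 | siloxycyclopropane: CH(CH3) bridging C3 and C5 of 21 on the face opposite C20, C3–OSiEt3 retained (CH3 epimers) | C=C1CC[C@]23C(C)[C@@]2(O[Si](CC)(CC)CC)CC[C@@]3(C)[C@@H]1CC/C(C)=C/CO[Si](c4ccccc4)(c4ccccc4)C(C)(C)C
F2 | step 11 | (9R,10S)-15-(tert-butyldiphenylsilyloxy)-5-chloro-18-nor-ent-labda-8(17),13E-dien-3-one (C4 and C5 epimers) | C=C1CCC2(Cl)C(C)C(=O)CC[C@@]2(C)[C@@H]1CC/C(C)=C/CO[Si](c3ccccc3)(c3ccccc3)C(C)(C)C
F3 | step 11 | (9R,10S)-15-(tert-butyldiphenylsilyloxy)-18-nor-ent-labda-4,8(17),13E-trien-3-one | C=C1CCC2=C(C)C(=O)CC[C@@]2(C)[C@@H]1CC/C(C)=C/CO[Si](c3ccccc3)(c3ccccc3)C(C)(C)C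
F4 | step 12 | (3R,5S,9R,10S)-3-[(2R,4S)-2-tert-butyl-4-methyl-5-oxo-1,3-dioxolan-4-yl]-15-(tert-butyldiphenylsilyloxy)-A-nor-ent-labda-8(17),13E-dien-3-ol | C=C1CC[C@H]2[C@@](C)(CC[C@]2(O)[C@]3(C)O[C@@H](C(C)(C)C)OC3=O)[C@@H]1CC/C(C)=C/CO[Si](c4ccccc4)(c4ccccc4)C(C)(C)C
F5 | step 12 | (3R,5S,9R,10S)-15-(tert-butyldiphenylsilyloxy)-3-[(R)-1,2-dihydroxypropan-2-yl]-A-nor-ent-labda-8(17),13E-dien-3-ol | C=C1CC[C@H]2[C@@](C)(CC[C@]2(O)[C@](C)(O)CO)[C@@H]1CC/C(C)=C/CO[Si](c3ccccc3)(c3ccccc3)C(C)(C)C
F6 | step 13 | trimethylsilyl ether of 25 at the C3 oxygen | C=C1CC[C@H]2[C@@](C)(CC[C@]2(O[Si](C)(C)C)[C@@]3(C)CO3)[C@@H]1CC/C(C)=C/CO[Si](c4ccccc4)(c4ccccc4)C(C)(C)C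
F7 | step 13 | (4S,5S,9R,10S)-15-(tert-butyldiphenylsilyloxy)-18-(trimethylsilyloxy)-ent-labda-8(17),13E-dien-3-one | C=C1CC[C@H]2[C@@](C)(CCC(=O)[C@]2(C)CO[Si](C)(C)C)[C@@H]1CC/C(C)=C/CO[Si](c3ccccc3)(c3ccccc3)C(C)(C)C
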